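**The question.** I wanted to know which way of adding X or Z to the catalyst D leaves the most G after 40 h.

| flask | Z | X | D | temperature | remark | time |
|---|---|---|---|---|---|---|
| dusk | 0.064 M | 0.0768 M | 3.2 mM | 40 °C | run made earlier |  |
| summer | 0.096 M | 0.0768 M | 3.2 mM | 40 °C | run made earlier |  |
| north-west | 0.064 M | 0.0768 M (fed, over 25 h) | 3.2 mM | 40 °C | all else is in the flask from the start; the feed brings no volume worth counting | 40 h |
| south-east | 0.064 M | 0.0768 M (in portions, 3, over 25 h) | 3.2 mM | 40 °C | first portion at the start, last at 25 h | 40 h |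
| south | 0.064 M (fed, over 25 h) | 0.0768 M | 3.2 mM | 40 °C | all else is in the flask from the start; the feed brings no volume worth counting | 40 h |
| east | 0.064 M (fed, over 25 h) | 0.0768 M | 3.2 mM |  | the addition at 20 °C, then warmed to 40 °C; the feed brings no volume worth counting | 40 h |

- dusk (time / h: G / %, Z / %): 6.00: 17.9, 38.5; 12.0: 29.5, 15.2; 15.0: 32.2, 9.0; 25.0: 37.4, 1.7; 30.0: 38.4, 1.1; 40.0: 39.6, 0.4
- summer (time / h: G / %, Z / %): 0.200: 0.1, 96.2; 0.667: 0.7, 88.9; 1.00: 1.4, 84.6; 1.50: 3.2, 77.9; 2.50: 6.2, 66.8; 3.00: 7.0, 62.2; 4.00: 10.3, 54.0

(readings scatter by 0.3 percentage points)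

- the best flask by amount of G, in percent of the Z charged; "all alike" if 1.5 percentage points covers them all (north-west / south-east / south / east / all alike)
- amount of G at the end, in percent of the Z charged, north-west
- amount of G at the end, in percent of the Z charged, south-east
- amount of G at the end, in percent of the Z charged, south
- amount of G at the end, in percent of the Z charged, east

- the earlier runs do not show what temperature does; that part of a forecast is a guess

**Going to logarithms.** I worked with the logarithm of Z, since anything that loses the same fraction every hour falls on a straight line there. In dusk, Z reached 38.5 % at 6.00 h, so the slope k was 0.159 h⁻¹. Later in dusk the slope was 0.164 h⁻¹, and summer, with more Z, gave 0.154 h⁻¹. So the fall looked pseudo-first-order in Z. Dividing the natural logarithm of 2 by k gave the Z half-life, 4.36 h, the time in which whatever Z stands in the flask halves, a reading that holds for 3.2 mM of D at 40 °C.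

**First instants.** In summer at 0.200 h, Z had lost 3.8 percentage points while G showed 0.1 %, so Z went first into something unseen.

**The middle.** In dusk at 12.0 h, 55 points of the charge was neither Z nor G. G still climbed, to 32.2 % at 15.0 h.

**The end.** In dusk at 40.0 h, Z stood at 0.4 % and G at 39.6 %, so 60 points of the charge had gone elsewhere.

**Fed Z.** In south, I reasoned, Z settles where its feed equals its loss, at 25.1 % of the charge, since the feed lasts 5.74 half-lives. The 3.44 half-lives after the feed should leave 2.31 %. I reckoned no G from this.

**The forecast.** It named south: 23 % for north-west, 26 % for south-east, 46 % for south (range 41 % to 54 %) and 39 % for east, noting that selectivity “looks worse at higher Z”.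

**The result.** North-west gave 26.0 %, south-east 25.5 %, south 29.9 % and east 37.6 %, so east was best, and south fell 16 points short of the forecast.

    Z + D → D + J (k = 56.0 L mol⁻¹ h⁻¹, Ea = 57.0 kJ mol⁻¹)
    D + J ⇌ E (K = 10.0 L mol⁻¹, k = 2500 L mol⁻¹ h⁻¹, Ea = 36.0 kJ mol⁻¹, ΔH = 19.0 kJ mol⁻¹)
    X + E → D + G (k = 98.0 L mol⁻¹ h⁻¹, Ea = 45.0 kJ mol⁻¹)
    J → Q (k = 0.130 h⁻¹, Ea = 92.0 kJ mol⁻¹)
    X ⇌ L (K = 2.40, k = 0.0900 h⁻¹, Ea = 113 kJ mol⁻¹, ΔH = −90.0 kJ mol⁻¹)
    (constants at 40 °C)

**Two clocks.** In south-east at 4.38 h, X had a half-life of 7.7 h by its forward passing into L alone, longer than the 4.36 h I had read for Z, and that forward passing used X 1.7 times as fast as the step making G. By the end of south-east that ratio was 74. Counting the loss of Z as proportional to D, I reckoned for a flask like south-east but with 0.0019 M of D a Z half-life of 7.34 h, which gave 2.29 % of Z at the end, and that flask held 2.02 %.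

The numbers in the tables are calculated from invented constants; noise was put on by code.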